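**Plan**

- Retrosynthesis: C12–C13 is cut first (B-alkyl Suzuki coupling), which separates a C13–C16 acetoxy enoate from the decalin. C11=C12 is traced to a lactone carbonyl, and ring B is then opened at C7–C8 and C9–C10.
- Enabling feature: ring B (C5–C10) is a cyclohexene whose C6=C7 bond sits one position off a [4+2] retron. With the alkene returned to C5=C6 and a nitrogen placed on C7, the C10 quaternary methyl, the trans C8 (C17)/C9 (C11) pair and the trans H5 are what an endo adduct of an E-fumarate (C8, C9) with a ring A vinylcyclohexene (C10, C5, C6, C7) gives once the nitrogen hands its hydrogen to C5 and leaves as N2.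
- Forward order: ring A is bought, ring B closes in the Diels–Alder step, a temporary C17–O–C11 lactone tells the two carboxyl carbons apart, the alkene is moved to C6=C7, the lactone is opened to the C9 vinyl group, and the side chain is joined last.
- Stereochemistry: C7 (transient), C8, C9 and C10 are set in the cycloaddition (E-alkenes, endo imide, (R,R)-bis(oxazoline) copper catalyst for the absolute sense). C5 comes from the suprafacial retro-ene. The C13=C14 geometry comes from a Z-enol triflate coupled with retention.

Key step: step 4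

Remark: labdane numbering is used for all bicyclic compounds. The target is the (5R,8S,9R,10S) enantiomer (ent-labdane series). The sense of induction of the copper catalyst is assigned from the square-planar chelate model, which is taken to hold for this diene.

**Route**

Step 1
Reactants: 1 β-cyclocitral (2,6,6-trimethylcyclohex-1-ene-1-carbaldehyde)
Product: 2 2-[(E)-2-iodoethenyl]-1,3,3-trimethylcyclohex-1-ene
Conditions: CrCl2 (6 equiv), CHI3 (2 equiv), THF, 0 → 23 °C
Reagents that add atoms: iodoform, IC(I)I
Why: Takai iodoolefination, in which the geminal dichromium species from CHI3 adds to the aldehyde and anti elimination should give the E-iodoalkene and so add C7.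

Step 2
Reactants: 2 2-[(E)-2-iodoethenyl]-1,3,3-trimethylcyclohex-1-ene, 3 di-tert-butyl hydrazine-1,2-dicarboxylate
Product: 4 di-tert-butyl 1-[(E)-2-(2,6,6-trimethylcyclohex-1-en-1-yl)ethenyl]hydrazine-1,2-dicarboxylate
Conditions: CuI (10 mol %), 1,10-phenanthroline (20 mol %), Cs2CO3, DMF, 80 °C
Reagents that add atoms: none
Why: Copper-catalysed Goldberg-type N-alkenylation of a hydrazide N–H by an alkenyl iodide, which runs with retention of alkene geometry and should stop after one vinylation of the symmetrical hydrazide.

Step 3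
Reactants: 5 ethyl fumaroyl chloride, 6 2-oxazolidinone
Product: 8 ethyl (E)-4-oxo-4-(2-oxooxazolidin-3-yl)but-2-enoate, via lithium oxazolidinide 7 (not isolated)
Conditions: 6, n-BuLi, THF, −78 °C; then 5, −78 → 0 °C
Reagents that add atoms: none
Why: N-acylation of the lithiated oxazolidinone by the acid chloride at low temperature is the standard entry to fumaroyl imides and leaves the E-alkene untouched.

Step 4
Reactants: 4 di-tert-butyl 1-[(E)-2-(2,6,6-trimethylcyclohex-1-en-1-yl)ethenyl]hydrazine-1,2-dicarboxylate, 8 ethyl (E)-4-oxo-4-(2-oxooxazolidin-3-yl)but-2-enoate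
Product: 9 endo cycloadduct (ring B with C5=C6; C7 N(Boc)NHBoc and C8 acyl oxazolidinone on the face opposite the C10 methyl; C9 CO2Et on the methyl face)
Conditions: [Cu((R,R)-t-Bu-box)](SbF6)2 (10 mol %; t-Bu-box = 2,2'-isopropylidenebis(4-tert-butyl-2-oxazoline)), CH2Cl2, −20 → 23 °C
Reagents that add atoms: none
Why: Proposed new method: the cationic divalent copper centre binds the imide of 8 as a square-planar s-cis chelate and the vinylogous ene-hydrazide 4 adds in a concerted, asynchronous [4+2] in which the hindered C9–C10 bond leads C7–C8, since the nitrogen lone pair raises the coefficient at C10 and chelation makes C9 the electrophilic terminus; the closest known reaction types are Cu(box)-catalysed cycloadditions of 1-carbamoyl dienes with acyl oxazolidinones, thermal Diels–Alder reactions of 1-hydrazinodienes, and cycloadditions of 2,6,6-trimethyl-1-vinylcyclohexene that create the C10 quaternary carbon, but their combination on this diene is without precedent. Ring B (C5–C10) closes by intermolecular [4+2] cycloaddition onto the purchased ring A and leaves the alkene at C5=C6. C8 and C9 come out trans because the dienophile is an E-alkene, and the C7 nitrogen is cis to C17 while C11 is cis to the C10 methyl because the imide reacts endo and the diene carries nitrogen outside at C7 and the methyl inside at C10. The absolute sense follows from the ligand: in the chelate the tert-butyl group of the (R,R)-ligand beside the enoyl arm covers the Re face of C8, so C7 should bond to the Si face of C8, which fixes C7, C8, C9 and C10 as the target requires. The step needs regio-, endo and facial selectivity, secured respectively by the pairing of the nitrogen-bearing C7 with the imide α-carbon C8, by the C4 gem-dimethyl group beneath C5, which leaves room only for hydrogen on C9 and so keeps the ester exo and the imide endo, and by the C2-symmetric ligand. The twisted s-cis ground state of the diene and its inside methyl are expected to be offset by the doubly activated, cationic dienophile.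

Step 5
Reactants: 9 endo cycloadduct
Product: 10 C17 alcohol (C8 CH2OH, C9 CO2Et, C7 N(Boc)NHBoc, C5=C6)
Conditions: NaBH4 (4 equiv), THF/H2O (4:1), 0 → 23 °C
Reagents that add atoms: none
Why: Borohydride reduction of an N-acyl oxazolidinone to the primary alcohol in aqueous THF is selective over the ethyl ester and the carbamates, and no stereocentre is touched.

Step 6
Reactants: 10 C17 alcohol
Product: 11 C7-hydrazido trans-fused γ-lactone (C17–O–C11(=O), C5=C6)
Conditions: PPTS (10 mol %), toluene, 80 °C
Reagents that add atoms: none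
Why: Acid-catalysed lactonisation (intramolecular transesterification) of the trans-diequatorial CH2OH/CO2Et pair with loss of ethanol should give the trans-fused γ-lactone under conditions the Boc groups tolerate, and it removes every carbonyl from the reach of the future hydrazine.

Step 7
Reactants: 11 C7-hydrazido trans-fused γ-lactone
Product: 13 C7 hydrazine lactone (C7 NHNH2, C5=C6), via bis(trimethylsilyl carbamate) 12 (not isolated)
Conditions: TMSOTf (5 equiv), 2,6-lutidine (7 equiv), CH2Cl2, 0 → 23 °C; then MeOH, 0 °C; used crude under argon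
Reagents that add atoms: none
Why: Non-protic Boc cleavage, in which silylation of each carbamate carbonyl expels isobutene and methanolysis of the silyl carbamates then releases CO2, should free the hydrazine without acid that could ionise the allylic C7–N bond or move the alkene.

Step 8
Reactants: 13 C7 hydrazine lactone
Product: 16 C6=C7 trans-decalin lactone (H5 anti to the C10 methyl), via N'-nosyl hydrazide 14 (not isolated), via allylic diazene 15 (not isolated)
Conditions: 2-nitrobenzenesulfonyl chloride (1.05 equiv), Et3N (3 equiv), THF, −30 → 23 °C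
Reagents that add atoms: none
Why: Sulfonylation of the hydrazine (either nitrogen leads to the same diazene), amine-induced loss of 2-nitrobenzenesulfinate and retro-ene fragmentation of the monoalkyl diazene (allylic diazene rearrangement) should expel N2 while the N–H hydrogen passes suprafacially to C5 on the face that carried the pseudoaxial C7 nitrogen, anti to the C10 methyl, so that the alkene moves to C6=C7 and the trans ring fusion is set.

Step 9
Reactants: 16 C6=C7 trans-decalin lactone
Product: 17 lactol (C11 hemiacetal, mixture of anomers)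
Conditions: i-Bu2AlH (1.1 equiv), CH2Cl2, −78 °C; Rochelle salt work-up
Reagents that add atoms: none
Why: Partial reduction of a γ-lactone with i-Bu2AlH at low temperature stops at the lactol because the tetrahedral aluminate survives until work-up.

Step 10
Reactants: 17 lactol
Product: 18 C9-vinyl C17 alcohol
Conditions: Ph3PCH3Br (4 equiv), KOt-Bu (3.8 equiv), THF, 0 → 50 °C
Reagents that add atoms: methyltriphenylphosphonium bromide, C[P+](c1ccccc1)(c1ccccc1)c1ccccc1.[Br-]
Why: Wittig methylenation of the open hydroxy aldehyde form of the lactol adds C12 and frees the C17 alcohol, and the C9 centre next to the aldehyde already holds its more stable equatorial configuration.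

Step 11
Reactants: 18 C9-vinyl C17 alcohol
Product: 19 C9-vinyl C17 tert-butyldimethylsilyl ether
Conditions: TBSCl, imidazole, CH2Cl2, 23 °C
Reagents that add atoms: tert-butyldimethylsilyl chloride, CC(C)(C)[Si](C)(C)Cl
Why: Standard imidazole-mediated silylation of a primary alcohol, which shields C17 through the hydroboration and the coupling.

Step 12
Reactants: 20 tert-butyl 4-chloro-3-oxobutanoate
Product: 21 tert-butyl 4-acetoxy-3-oxobutanoate
Conditions: KOAc (1.5 equiv), AcOH (0.5 equiv), DMF, 23 °C
Reagents that add atoms: potassium acetate, CC(=O)[O-].[K+]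
Why: SN2 displacement of the activated α-chloroketone chloride by acetate, buffered so that the keto ester is not enolised.

Step 13
Reactants: 21 tert-butyl 4-acetoxy-3-oxobutanoate
Product: 23 tert-butyl (Z)-4-acetoxy-3-(trifluoromethylsulfonyloxy)but-2-enoate, via lithium Z-enolate 22 (not isolated)
Conditions: LiOTf (1.2 equiv), Et3N (1.3 equiv), Tf2O (1.1 equiv), CH2Cl2, −78 → 0 °C
Reagents that add atoms: triflic anhydride, O=S(=O)(OS(=O)(=O)C(F)(F)F)C(F)(F)F
Why: O-triflation of the lithium-chelated enolate of a β-keto ester in a non-coordinating solvent places the triflate cis to the ester (Z) under conditions mild enough for the acetate.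

Step 14
Reactants: 19 C9-vinyl C17 tert-butyldimethylsilyl ether, 23 tert-butyl (Z)-4-acetoxy-3-(trifluoromethylsulfonyloxy)but-2-enoate
Product: 25 tert-butyl 16-acetoxy-17-(tert-butyldimethylsilyloxy)-ent-labda-6,13E-dien-15-oate, via B-alkyl-9-BBN borane 24 (not isolated)
Conditions: 9-BBN-H, THF, 0 → 23 °C; then 23, PdCl2(dppf) (5 mol %), AsPh3 (5 mol %), K3PO4 (3 M aq), DMF, 23 °C
Reagents that add atoms: none
Why: Anti-Markovnikov hydroboration of the monosubstituted vinyl group (the ring alkene is too hindered for 9-BBN) followed by B-alkyl Suzuki–Miyaura coupling, in which zerovalent palladium inserts into the C–OTf bond with retention, forms C12–C13 with the chain cis to the ester and so gives the 13E alkene.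

Step 15
Reactants: 25 tert-butyl 16-acetoxy-17-(tert-butyldimethylsilyloxy)-ent-labda-6,13E-dien-15-oate
Product: 26 16-acetoxy-17-hydroxy-ent-labda-6,13E-dien-15-oic acid
Conditions: TFA/CH2Cl2 (1:4), H2O (5 equiv), 0 → 23 °C; then aq NaHCO3/THF, 0 °C, 10 min; acidify to pH 4
Reagents that add atoms: none
Why: Acidolysis cleaves the tert-butyl ester (loss of isobutene) and the primary silyl ether in one operation while the acetate, the enoate and the disubstituted ring alkene are stable, and the brief bicarbonate wash removes any C17 trifluoroacetate.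

Step 16
Reactants: 26 16-acetoxy-17-hydroxy-ent-labda-6,13E-dien-15-oic acid
Product: 27 16-acetoxy-17-oxo-ent-labda-6,13E-dien-15-oic acid (target, CNP0217581.1)
Conditions: Dess–Martin periodinane (1.3 equiv), NaHCO3, CH2Cl2, 0 → 23 °C; Na2S2O3 work-up at pH 5
Reagents that add atoms: none
Why: Dess–Martin oxidation of the primary alcohol under near-neutral conditions tolerates the free acid and comes last, so that the β,γ-unsaturated aldehyde with its equatorial C8 formyl group meets neither acid nor base.

**Compound list**

1 | β-cyclocitral (2,6,6-trimethylcyclohex-1-ene-1-carbaldehyde) | CC1=C(C=O)C(C)(C)CCC1 | starting material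
2 | 2-[(E)-2-iodoethenyl]-1,3,3-trimethylcyclohex-1-ene | CC1=C(/C=C/I)C(C)(C)CCC1 | intermediate
3 | di-tert-butyl hydrazine-1,2-dicarboxylate | CC(C)(C)OC(=O)NNC(=O)OC(C)(C)C | starting material
4 | di-tert-butyl 1-[(E)-2-(2,6,6-trimethylcyclohex-1-en-1-yl)ethenyl]hydrazine-1,2-dicarboxylate | CC1=C(/C=C/N(NC(=O)OC(C)(C)C)C(=O)OC(C)(C)C)C(C)(C)CCC1 | intermediate
5 | ethyl fumaroyl chloride (ethyl (E)-4-chloro-4-oxobut-2-enoate) | CCOC(=O)/C=C/C(=O)Cl | starting material
6 | 2-oxazolidinone | O=C1NCCO1 | starting material
7 | lithium 2-oxooxazolidin-3-ide | [Li+].O=C1[N-]CCO1 | intermediate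
8 | ethyl (E)-4-oxo-4-(2-oxooxazolidin-3-yl)but-2-enoate | CCOC(=O)/C=C/C(=O)N1CCOC1=O | intermediate
9 | endo cycloadduct: ethyl 7-[1,2-bis(tert-butoxycarbonyl)hydrazin-1-yl]-8-(2-oxooxazolidine-3-carbonyl)-4,4,10-trimethyl-Δ5-octalin-9-carboxylate (N7 and C17 anti to the C10 methyl, C11 syn) | CCOC(=O)[C@@H]1[C@@H](C(=O)N3CCOC3=O)[C@@H](N(NC(=O)OC(C)(C)C)C(=O)OC(C)(C)C)C=C2C(C)(C)CCC[C@@]12C | intermediate
10 | C17 alcohol: ethyl 7-[1,2-bis(tert-butoxycarbonyl)hydrazin-1-yl]-8-(hydroxymethyl)-4,4,10-trimethyl-Δ5-octalin-9-carboxylate | CCOC(=O)[C@@H]1[C@@H](CO)[C@@H](N(NC(=O)OC(C)(C)C)C(=O)OC(C)(C)C)C=C2C(C)(C)CCC[C@@]12C | intermediate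
11 | C7-hydrazido trans-fused γ-lactone (C17–O–C11(=O), C5=C6) | O=C3[C@@H]1[C@@H](CO3)[C@@H](N(NC(=O)OC(C)(C)C)C(=O)OC(C)(C)C)C=C2C(C)(C)CCC[C@@]12C | intermediate
12 | bis(trimethylsilyl carbamate) of the C7 hydrazine lactone | O=C3[C@@H]1[C@@H](CO3)[C@@H](N(NC(=O)O[Si](C)(C)C)C(=O)O[Si](C)(C)C)C=C2C(C)(C)CCC[C@@]12C | intermediate
13 | C7 hydrazine lactone (C7 NHNH2, C5=C6) | O=C3[C@@H]1[C@@H](CO3)[C@@H](NN)C=C2C(C)(C)CCC[C@@]12C | intermediate
14 | N'-(2-nitrobenzenesulfonyl) hydrazide of the lactone | O=C3[C@@H]1[C@@H](CO3)[C@@H](NNS(=O)(=O)c4ccccc4[N+](=O)[O-])C=C2C(C)(C)CCC[C@@]12C | intermediate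
15 | C7 allylic diazene lactone | O=C3[C@@H]1[C@@H](CO3)[C@@H](N=N)C=C2C(C)(C)CCC[C@@]12C | intermediate
16 | C6=C7 trans-decalin lactone (H5 and C17 anti to the C10 methyl, C11 syn) | O=C3[C@@H]1[C@@H](CO3)C=C[C@@H]2C(C)(C)CCC[C@@]12C | intermediate
17 | lactol (C11 hemiacetal, anomeric mixture) | OC3[C@@H]1[C@@H](CO3)C=C[C@@H]2C(C)(C)CCC[C@@]12C | intermediate
18 | C9-vinyl C17 alcohol | C=C[C@@H]1[C@@H](CO)C=C[C@@H]2C(C)(C)CCC[C@@]12C | intermediate
19 | C9-vinyl C17 tert-butyldimethylsilyl ether | C=C[C@@H]1[C@@H](CO[Si](C)(C)C(C)(C)C)C=C[C@@H]2C(C)(C)CCC[C@@]12C | intermediate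
20 | tert-butyl 4-chloro-3-oxobutanoate | ClCC(=O)CC(=O)OC(C)(C)C | starting material
21 | tert-butyl 4-acetoxy-3-oxobutanoate | CC(=O)OCC(=O)CC(=O)OC(C)(C)C | intermediate
22 | lithium (Z)-enolate of tert-butyl 4-acetoxy-3-oxobutanoate | CC(=O)OC/C([O-])=C/C(=O)OC(C)(C)C.[Li+] | intermediate
23 | tert-butyl (Z)-4-acetoxy-3-(trifluoromethylsulfonyloxy)but-2-enoate | CC(=O)OC/C(OS(=O)(=O)C(F)(F)F)=C/C(=O)OC(C)(C)C | intermediate
24 | B-alkyl-9-BBN borane (boron on C12 of the silyl ether) | C(CB1C2CCCC1CCC2)[C@@H]1[C@@H](CO[Si](C)(C)C(C)(C)C)C=C[C@@H]2C(C)(C)CCC[C@@]12C | intermediate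
25 | tert-butyl 16-acetoxy-17-(tert-butyldimethylsilyloxy)-ent-labda-6,13E-dien-15-oate | CC(=O)OC/C(=C/C(=O)OC(C)(C)C)CC[C@@H]1[C@@H](CO[Si](C)(C)C(C)(C)C)C=C[C@@H]2C(C)(C)CCC[C@@]12C | intermediate
26 | 16-acetoxy-17-hydroxy-ent-labda-6,13E-dien-15-oic acid | CC(=O)OC/C(=C/C(=O)O)CC[C@@H]1[C@@H](CO)C=C[C@@H]2C(C)(C)CCC[C@@]12C | intermediate
27 | (5R,8S,9R,10S)-16-acetoxy-17-oxo-ent-labda-6,13E-dien-15-oic acid (CNP0217581.1) | CC(=O)OC/C(=C/C(=O)O)CC[C@@H]1[C@@H](C=O)C=C[C@@H]2C(C)(C)CCC[C@@]12C | target

**Count**

Total steps: 16. Longest linear sequence: 13 steps (steps 1, 2, 4 to 11, 14 to 16, from β-cyclocitral).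

**Steps most likely to fail**

Step 4 (proposed new method). The twisted diene with its tetrasubstituted terminus may add too slowly to the catalyst-bound dienophile, the carbamate groups may compete with the imide for copper, or the facial selectivity may be low. The fallback replaces catalyst control by a covalently bound auxiliary and a stoichiometric Lewis acid, which is known chemistry. It sets out from 5 and 4. Acid chloride 5 would be acylated onto lithiated, commercially available (S)-4-benzyl-2-oxazolidinone to give ethyl (E)-4-[(4S)-4-benzyl-2-oxooxazolidin-3-yl]-4-oxobut-2-enoate F1. Cycloaddition of 4 with F1 promoted by Et2AlCl (1.4 equiv, CH2Cl2, −78 → −30 °C) should proceed through the aluminium chelate, whose benzyl group shields the Re face of C8, and give the auxiliary-bearing endo cycloadduct F2, from which any minor diastereomer can be removed by chromatography. Reduction with NaBH4 in aqueous THF then releases the auxiliary, and the route is rejoined at compound 10.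

Step 7 (with step 8). The free allylic hydrazine may be oxidised by air, attack the lactone of a second molecule, or be sulfonylated more than once, and the second Boc group may be lost slowly. The fallback avoids the free hydrazine by reversing the order of events. It sets out from 11, whose carbamate N–H would be deprotonated (NaH, THF, 0 °C) and sulfonylated with 2-nitrobenzenesulfonyl chloride to give the N'-(2-nitrobenzenesulfonyl) bis-Boc hydrazide lactone F3. Removal of both Boc groups from F3 (TMSOTf, 2,6-lutidine; MeOH) then gives the sulfonyl hydrazide directly. The route is rejoined at compound 14, which goes on to 15 and 16 on addition of Et3N as in step 8.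

Step 14. Zerovalent palladium may ionise the allylic acetate of the triflate or of the product, the aqueous base may hydrolyse the acetate, and transmetalation of the hindered borane may be slow. The fallback carries the C16 oxygen as an ether through the coupling and adds the acetate afterwards. It sets out from 20 and from 19 (as its borane 24). Chloride 20 would be displaced by 4-methoxybenzyl alcohol (NaH, 2.2 equiv, THF) to give tert-butyl 4-(4-methoxybenzyloxy)-3-oxobutanoate F4. Z-selective triflation (Tf2O, aqueous LiOH, toluene, 5 °C) would give tert-butyl (Z)-4-(4-methoxybenzyloxy)-3-(trifluoromethylsulfonyloxy)but-2-enoate F5. Coupling of F5 with borane 24 under the conditions of step 14 would give the C16 4-methoxybenzyl ether of the protected labdane F6. DDQ in wet CH2Cl2 would give the C16 allylic alcohol F7, and acetylation (Ac2O, pyridine, DMAP) rejoins the route at compound 25.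

**Further compounds**

F1 | step 4 | ethyl (E)-4-[(4S)-4-benzyl-2-oxooxazolidin-3-yl]-4-oxobut-2-enoate | CCOC(=O)/C=C/C(=O)N1[C@@H](Cc2ccccc2)COC1=O
F2 | step 4 | auxiliary-bearing endo cycloadduct | CCOC(=O)[C@@H]1[C@@H](C(=O)N3[C@@H](Cc4ccccc4)COC3=O)[C@@H](N(NC(=O)OC(C)(C)C)C(=O)OC(C)(C)C)C=C2C(C)(C)CCC[C@@]12C
F3 | step 7 | N'-(2-nitrobenzenesulfonyl) bis-Boc hydrazide lactone | O=C3[C@@H]1[C@@H](CO3)[C@@H](N(N(C(=O)OC(C)(C)C)S(=O)(=O)c4ccccc4[N+](=O)[O-])C(=O)OC(C)(C)C)C=C2C(C)(C)CCC[C@@]12C
F4 | step 14 | tert-butyl 4-(4-methoxybenzyloxy)-3-oxobutanoate | COc1ccc(COCC(=O)CC(=O)OC(C)(C)C)cc1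
F5 | step 14 | tert-butyl (Z)-4-(4-methoxybenzyloxy)-3-(trifluoromethylsulfonyloxy)but-2-enoate | COc1ccc(COC/C(OS(=O)(=O)C(F)(F)F)=C/C(=O)OC(C)(C)C)cc1
F6 | step 14 | C16 4-methoxybenzyl ether of the protected labdane | COc1ccc(COC/C(=C/C(=O)OC(C)(C)C)CC[C@@H]2[C@@H](CO[Si](C)(C)C(C)(C)C)C=C[C@@H]3C(C)(C)CCC[C@@]23C)cc1
F7 | step 14 | C16 allylic alcohol (tert-butyl 16-hydroxy-17-(tert-butyldimethylsilyloxy)-ent-labda-6,13E-dien-15-oate) | OC/C(=C/C(=O)OC(C)(C)C)CC[C@@H]1[C@@H](CO[Si](C)(C)C(C)(C)C)C=C[C@@H]2C(C)(C)CCC[C@@]12C
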